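## Retrosynthetic overview

1. The target comes from a dibenzyl ether (O5 of ring A and the 4-hydroxyphenyl oxygen) by one neutral hydrogenolysis.
2. Key disconnection: ring A (the phloroglucinol carbocycle) and ring B (the lactone) are opened together to a 3,6-disubstituted 4-benzyloxy-2-pyranone. Forward, a Claisen-type pyranone-to-acylphloroglucinol ring transformation is followed in the same flask by lactonisation. Only the phenol next to the ketone is free beside the side chain, so the 8-acyl regiochemistry is fixed.
3. The C4 stereocentre is set earlier, on the pyranone, by an isothiourea-catalysed Michael addition–lactonisation with 4-benzyloxycinnamic acid. The temporary enol lactone is opened with benzyl alcohol and the freed 4-OH is benzylated.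
4. The 3-phenylpropanoyl chain comes from acylation of the dianion of triacetic acid lactone with methyl 3-phenylpropanoate.
5. Ring order: pyranone (bought), temporary enol lactone (formed, then opened), then ring A and ring B in one operation, in which the pyranone ring is consumed.

Assumption: the (2R,3S) enantiomer of the isothiourea catalyst is taken to give the (S) centre from its usual facial model; if the sense is the opposite, the (2S,3R) catalyst is used and nothing else changes.

## Route

Step 1
Reactants: 1 4-hydroxy-6-methyl-2H-pyran-2-one (triacetic acid lactone); 2 methyl 3-phenylpropanoate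
Product: 3 4-hydroxy-6-(2-oxo-4-phenylbutyl)-2H-pyran-2-one
Conditions: LiN(i-Pr)2 (commercial solution, 3.2 equiv), THF, −78 to 0 °C; then 2, −78 °C to rt; aq. HCl
Reagents that add atoms: none
Why: Claisen-type acylation of the pyranone dianion: after the 4-OH, the 6-methyl group is deprotonated and this vinylogous carbanion attacks the ester carbonyl, the third equivalent of base absorbing the more acidic keto-methylene of the product; no stereocentre is formed.

Step 2
Reactants: 3 4-hydroxy-6-(2-oxo-4-phenylbutyl)-2H-pyran-2-one; 4 (E)-3-[4-(benzyloxy)phenyl]prop-2-enoic acid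
Product: 7 benzyl (3S)-3-[4-(benzyloxy)phenyl]-3-[4-hydroxy-2-oxo-6-(2-oxo-4-phenylbutyl)-2H-pyran-3-yl]propanoate, via mixed pivalic anhydride 5 (not isolated), via bicyclic enol lactone 6 (not isolated)
Conditions: 4, t-BuCOCl, i-Pr2NEt, CH2Cl2, 0 °C; then 3, (2R,3S)-3-isopropyl-2-phenyl-3,4-dihydro-2H-benzo[4,5]thiazolo[3,2-a]pyrimidine (10 mol %), i-Pr2NEt, 0 °C to rt; then BnOH, 4-(dimethylamino)pyridine (cat.), rt
Reagents that add atoms: benzyl alcohol, OCc1ccccc1
Why: Isothiourea-catalysed Michael addition–lactonisation through an α,β-unsaturated acyl ammonium ion: the catalyst is acylated by anhydride 5 at the cinnamoyl carbonyl, the pyranone (a cyclic 1,3-dicarbonyl, far more acidic than the side-chain methylene) adds through C3 to the β-carbon on the face of the s-cis acyl ammonium not shielded by the phenyl group of the catalyst, which sets the (S) centre, O4 then closes enol lactone 6 and releases the catalyst, and benzyl alcohol opens this activated enol ester (not the vinylogous pyranone lactone) to free the 4-OH.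

Step 3
Reactants: 7 benzyl (3S)-3-[4-(benzyloxy)phenyl]-3-[4-hydroxy-2-oxo-6-(2-oxo-4-phenylbutyl)-2H-pyran-3-yl]propanoate
Product: 8 benzyl (3S)-3-[4-(benzyloxy)-2-oxo-6-(2-oxo-4-phenylbutyl)-2H-pyran-3-yl]-3-[4-(benzyloxy)phenyl]propanoate
Conditions: BnOH, PPh3, DIAD, THF, 0 °C to rt
Reagents that add atoms: benzyl alcohol, OCc1ccccc1
Why: Mitsunobu O-alkylation: only the pyranone 4-OH (pKa about 5) is acidic enough to act as the pronucleophile, so it is benzylated under neutral conditions without touching the side-chain methylene, the ester or the stereocentre.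

Step 4
Reactants: 8 benzyl (3S)-3-[4-(benzyloxy)-2-oxo-6-(2-oxo-4-phenylbutyl)-2H-pyran-3-yl]-3-[4-(benzyloxy)phenyl]propanoate
Product: 10 (4S)-5-(benzyloxy)-4-[4-(benzyloxy)phenyl]-7-hydroxy-8-(3-phenylpropanoyl)-3,4-dihydro-2H-chromen-2-one, via open-chain acylphloroglucinol ester 9 (not isolated)
Conditions: NaOBn (1 M in BnOH, 3 equiv), THF, 60 °C; then HCl (4 M in dioxane) to pH 1, PhMe, 80 °C, same flask
Reagents that add atoms: none
Why: Proposed new method: benzyloxide (matched to the ether and ester groups, so alkoxide exchange is invisible) opens the pyranone at C2 to a (Z)-3-benzyloxy-5,7-dioxo enoate in which the diketone carbanion and the ester carbonyl sit cis on the double bond, a 6-exo Claisen condensation and loss of benzyloxide then give the aromatic acylphloroglucinol 9 (ring A), aldol-type closures being blocked because the former pyranone C3 is an sp2 carbon without hydrogen, and since the former pyranone O4 is a benzyl ether the only free phenol beside the side chain is the one next to the ketone, onto which the ester lactonises under acid (ring B) without touching the stereocentre; the closest known reaction type is the biomimetic Claisen cyclisation of 6-(2-oxoalkyl)-4-hydroxy- and 4-methoxy-2-pyranones (masked 3,5,7-triketo esters) to acylphloroglucinols with Mg(OMe)2.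

Step 5
Reactants: 10 (4S)-5-(benzyloxy)-4-[4-(benzyloxy)phenyl]-7-hydroxy-8-(3-phenylpropanoyl)-3,4-dihydro-2H-chromen-2-one
Product: 11 (4S)-5,7-dihydroxy-4-(4-hydroxyphenyl)-8-(3-phenylpropanoyl)-3,4-dihydro-2H-chromen-2-one
Conditions: H2 (1 atm), Pd/C, EtOAc, rt
Reagents that add atoms: none
Why: Catalytic hydrogenolysis of the two aryl benzyl ethers under neutral conditions, which leaves the hydrogen-bonded aryl ketone, the lactone and the stereocentre (no C–O bond at the benzylic methine) untouched.

## Compound list

1 | 4-hydroxy-6-methyl-2H-pyran-2-one (triacetic acid lactone) | CC1=CC(O)=CC(=O)O1 | starting material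
2 | methyl 3-phenylpropanoate | COC(=O)CCc1ccccc1 | starting material
3 | 4-hydroxy-6-(2-oxo-4-phenylbutyl)-2H-pyran-2-one | O=C(CCc1ccccc1)CC1=CC(O)=CC(=O)O1 | intermediate
4 | (E)-3-[4-(benzyloxy)phenyl]prop-2-enoic acid | OC(=O)/C=C/c1ccc(OCc2ccccc2)cc1 | starting material
5 | (E)-3-[4-(benzyloxy)phenyl]prop-2-enoic 2,2-dimethylpropanoic anhydride | CC(C)(C)C(=O)OC(=O)/C=C/c1ccc(OCc2ccccc2)cc1 | intermediate
6 | (4S)-4-[4-(benzyloxy)phenyl]-7-(2-oxo-4-phenylbutyl)-3,4-dihydro-2H,5H-pyrano[4,3-b]pyran-2,5-dione | O=C1C[C@@H](c2ccc(OCc3ccccc3)cc2)C2=C(O1)C=C(CC(=O)CCc3ccccc3)OC2=O | intermediate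
7 | benzyl (3S)-3-[4-(benzyloxy)phenyl]-3-[4-hydroxy-2-oxo-6-(2-oxo-4-phenylbutyl)-2H-pyran-3-yl]propanoate | O=C(C[C@@H](c1ccc(OCc2ccccc2)cc1)C1=C(O)C=C(CC(=O)CCc2ccccc2)OC1=O)OCc1ccccc1 | intermediate
8 | benzyl (3S)-3-[4-(benzyloxy)-2-oxo-6-(2-oxo-4-phenylbutyl)-2H-pyran-3-yl]-3-[4-(benzyloxy)phenyl]propanoate | O=C(C[C@@H](c1ccc(OCc2ccccc2)cc1)C1=C(OCc2ccccc2)C=C(CC(=O)CCc2ccccc2)OC1=O)OCc1ccccc1 | intermediate
9 | benzyl (3S)-3-[6-(benzyloxy)-2,4-dihydroxy-3-(3-phenylpropanoyl)phenyl]-3-[4-(benzyloxy)phenyl]propanoate | O=C(C[C@@H](c1ccc(OCc2ccccc2)cc1)c1c(OCc2ccccc2)cc(O)c(C(=O)CCc2ccccc2)c1O)OCc1ccccc1 | intermediate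
10 | (4S)-5-(benzyloxy)-4-[4-(benzyloxy)phenyl]-7-hydroxy-8-(3-phenylpropanoyl)-3,4-dihydro-2H-chromen-2-one | O=C1C[C@@H](c2ccc(OCc3ccccc3)cc2)c2c(OCc3ccccc3)cc(O)c(C(=O)CCc3ccccc3)c2O1 | intermediate
11 | (4S)-5,7-dihydroxy-4-(4-hydroxyphenyl)-8-(3-phenylpropanoyl)-3,4-dihydro-2H-chromen-2-one | O=C1C[C@@H](c2ccc(O)cc2)c2c(O)cc(O)c(C(=O)CCc3ccccc3)c2O1 | target

## Step count and risks

Total step count: 5. Longest linear sequence: 5 steps (1 → 3 → 7 → 8 → 10 → 11).

The three steps most likely to fail are steps 4, 2 and 1.

Step 4 is the riskiest. The pyranone carbonyl of 8 is hindered by the C3 side chain and deactivated by the 4-benzyloxy group, so ring opening and Claisen closure may be slow. Retro-Claisen cleavage of the diketone, or partial loss of optical purity in the phenoxide stage, may compete. The fallback sets out from 3, which belongs to the unhindered substrate class for which this cyclisation is established. Mg(OMe)2 in MeOH at reflux converts 3 into 1-(2,4,6-trihydroxyphenyl)-3-phenylpropan-1-one F1. BnBr (1 equiv) and K2CO3 in acetone benzylate its most acidic, non-chelated 4-OH to give 1-[4-(benzyloxy)-2,6-dihydroxyphenyl]-3-phenylpropan-1-one F2. F2 then replaces the pyranone as the C-nucleophile in the isothiourea-catalysed Michael addition–lactonisation with anhydride 5 (1 equiv, same catalyst). Because the benzyl ether blocks the other neighbouring oxygen, the lactone closes on the phenol next to the ketone and gives 10 directly. Ring A is thus made first and alone, and the stereocentre and ring B come last. The route is rejoined at 10.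

Step 2 is the next risk. The electron-rich 4-benzyloxycinnamoyl ammonium ion may be a sluggish acceptor, and the acidic pyranone is a weak nucleophile. The fallback sets out from 3 and changes the activation mode to iminium catalysis at the aldehyde oxidation level. (E)-3-[4-(benzyloxy)phenyl]prop-2-enal F3 (a known, purchasable enal) and 3 are treated with (S)-2-[diphenyl(trimethylsilyloxy)methyl]pyrrolidine (20 mol %, enantiomer chosen for the 4S centre) and benzoic acid in CH2Cl2. Michael addition and hemiacetal closure give the lactol (4S)-4-[4-(benzyloxy)phenyl]-2-hydroxy-7-(2-oxo-4-phenylbutyl)-3,4-dihydro-2H,5H-pyrano[4,3-b]pyran-5-one F4 as an anomer mixture. Oxidation of the lactol with PhI(OAc)2 and catalytic 2,2,6,6-tetramethylpiperidin-1-oxyl gives 6, which is opened with benzyl alcohol as in step 2. The route is rejoined at 6.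

Step 1 is the third risk. The enolisable ester 2 can quench the dianion by proton transfer instead of acylating it. The fallback sets out from 1 and replaces the Claisen acylation by aldol addition and oxidation. The dianion of 1 (LiN(i-Pr)2, 2.2 equiv, THF, −78 °C) adds to 3-phenylpropanal F5 to give racemic 4-hydroxy-6-(2-hydroxy-4-phenylbutyl)-2H-pyran-2-one F6. Dess–Martin periodinane then oxidises the secondary alcohol to the ketone. The route is rejoined at 3.

## Further compounds

F1 | step 4 | 1-(2,4,6-trihydroxyphenyl)-3-phenylpropan-1-one | O=C(CCc1ccccc1)c1c(O)cc(O)cc1O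
F2 | step 4 | 1-[4-(benzyloxy)-2,6-dihydroxyphenyl]-3-phenylpropan-1-one | O=C(CCc1ccccc1)c1c(O)cc(OCc2ccccc2)cc1O
F3 | step 2 | (E)-3-[4-(benzyloxy)phenyl]prop-2-enal | O=C/C=C/c1ccc(OCc2ccccc2)cc1
F4 | step 2 | (4S)-4-[4-(benzyloxy)phenyl]-2-hydroxy-7-(2-oxo-4-phenylbutyl)-3,4-dihydro-2H,5H-pyrano[4,3-b]pyran-5-one (anomer mixture) | OC1C[C@@H](c2ccc(OCc3ccccc3)cc2)C2=C(O1)C=C(CC(=O)CCc3ccccc3)OC2=O
F5 | step 1 | 3-phenylpropanal | O=CCCc1ccccc1
F6 | step 1 | 4-hydroxy-6-(2-hydroxy-4-phenylbutyl)-2H-pyran-2-one (racemic) | OC(CCc1ccccc1)CC1=CC(O)=CC(=O)O1
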